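**Remarks before the route**

- The target is taken exactly as drawn in the SMILES: 5-[(8Z,15S)-15-hydroxyheptadec-8-en-1-yl]benzene-1,3-diol. Ring atoms are C1–C6 (OH on C1 and C3, chain on C5); chain atoms are C1'–C17', counted from the ring. Compound numbers 1–19 are those of the steps and of the compound list.
- Assumption for step 5: the (S)-BINAP–Ru catalyst reduces the 4-oxo ester in the same facial sense as it reduces β-keto esters (ester-chelated transition state), which gives the (S)-carbinol.

## Analysis of the target

Hansfordiol G is a 5-alkylresorcinol: one benzene ring (C1–C6, OH on C1 and C3) that carries on C5 an unbranched C17 chain (C1'–C17'), and no other ring. The chain holds only two stereo-elements, the Z-alkene C8'=C9' and the secondary carbinol C15' of S configuration (OH > C14' > C16' > H), whose two carbon substituents are an ethyl group and a long n-alkyl chain. Alkene and carbinol are separated by the pentamethylene spacer C10'–C14', and the alkene is seven methylenes (C1'–C7') from the ring, so neither element can control the other and each must be set on its own. The difficulty is therefore purity and convergence, not complexity: the E-isomer and the enantiomer would be practically inseparable from an oily lipid, and ethyl and n-alkyl are too alike for a catalyst to tell apart at a plain ketone or aldehyde unless a functional handle makes them different. The methylene stretches offer no functional group, so every polar C–C bond formation has to bring a handle and remove it again. Sensitive groups are the electron-rich free resorcinol (oxidation, electrophiles), the isolated Z-alkene (which rules out hydrogenolysis and harsh Lewis-acid or HBr demethylation and can isomerise through allylic radicals or metal hydrides) and the free secondary alcohol. The feature on which the strategy rests is the σ-bond C12'–C13' in the middle of the spacer: seen from there, the C15'–O bond is γ to C13' (a 4-oxygenated hexanoic acid in disguise) and C9' is three methylenes from C12' (a Δ5-alkenoic acid in disguise), so both halves can be written as carboxylic acids whose carboxyl groups are traceless.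

## Retrosynthetic reasoning

**19 ⇒ 18.** The last operation only frees three O–H groups. Target 19 is traced back to its tris-silyl ether 18, so that a single fluoride treatment ends the synthesis and nothing acidic, Lewis acidic or hydrogenolytic has to meet the Z-alkene. Methyl or benzyl ethers on the ring were avoided for that reason.

**18 ⇒ 9 + 15 (key disconnection, C12'–C13').** The bond is cut inside the unfunctionalised spacer, not at the alkene and not next to the carbinol. This splits 18 into the achiral Z-alkenoic acid 9 (arene, alkene, 19 carbons, no stereocentre) and the small chiral acid 15 (stereocentre, six carbons, nothing else). The forward reaction is a reductive, nickel-electrocatalysed doubly decarboxylative C(sp3)–C(sp3) cross-coupling of the two acids, activated in the flask as the redox-active esters 16 and 17; both carboxyl carbons leave, and no handle remains in the chain.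

The position is dictated by mechanism:
- The radical from 16 sits on C12', three methylenes from C9'; it is not allylic and has no 5-exo cyclisation mode.
- A cut one bond further out (C13'–C14') would give a hex-5-enyl-type radical, which cyclises fast, and would put the oxygen β to the metal-bound carbon.
- A cut one bond further in (C11'–C12') would give a homoallyl radical, whose reversible cyclopropylcarbinyl closure can scramble the alkene geometry.
- In 17 the oxygen is γ to the radical carbon, so β-elimination is impossible.
- A cathodic process is chosen over an anodic Kolbe coupling because the bis-oxygenated arene would be at risk at Kolbe potentials.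

**15 ⇒ 12 ⇒ 10.** Acid 15 is the ring-opened, O-silylated form of lactone 12. Lactone 12 is the retron of an asymmetric hydrogenation of the γ-keto ester 10. In 10 the ester group, not size, distinguishes the two arms of the ketone (ethyl versus CH2CH2CO2Et), which solves the ethyl/n-alkyl problem at the only stage where a handle exists. The same carboxyl group is later expelled in the key step.

**9 ⇒ 6 + 7.** The Z-alkene C8'=C9' is made early, as a supporting step, by a salt-free Wittig reaction of aldehyde 6 with the ylide 8 from the commercial carboxy-phosphonium salt 7. The salt brings the carboxyl handle for the key step for free. The geometry is fixed on a polar, purifiable acid, several steps before the end.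

**6 ⇒ 5 ⇒ 2 + 3; 2 ⇒ 1.** Aldehyde 6 comes from ester 5 by partial hydride reduction. The aryl–C1' bond of 5 is the simplest bond of the molecule and is formed by iron-catalysed coupling of the aryl Grignard reagent 4 (from bromide 2) with bromo ester 3. Bromide 2 is the bis-silyl ether of commercial 5-bromoresorcinol 1.

## Alternatives that were turned down

**Alternative 1:** the textbook cut at C8'=C9'.
- Forward key step: Z-selective Wittig olefination of aldehyde 6 with the ylide from [(7S)-7-[(tert-butyldimethylsilyl)oxy]nonyl]triphenylphosphonium bromide A1, which would give 18 directly. Its catalytic version is a Z-selective cross-metathesis of (3S)-dec-9-en-3-ol A2 with 5-(non-8-en-1-yl)benzene-1,3-diol A3.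
- Why turned down (Wittig version): the key step builds only the alkene and leaves the stereocentre to a separate linear sequence. A1 needs a chiral epoxide opening with a bifunctional C5 organometallic, protection, unmasking, halide formation and quaternisation: about five steps for a fragment that the chosen route obtains in two.
- Why turned down (metathesis version): by step count (about four) it is the strongest competitor. It was turned down on mechanism. A2 and A3 are sterically and electronically identical monosubstituted alkenes, so only an excess of one partner biases cross- over homo-metathesis. The kinetic Z-preference is eroded by secondary metathesis as conversion rises. E-isomer and homodimers would arise in the last C–C bond-forming step on an oily lipid, where they can hardly be removed.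

**Alternative 2:** cut at C15'–C16'.
- Forward key step: catalytic enantioselective addition of an ethylzinc reagent to (7Z)-15-{3,5-bis[(tert-butyldimethylsilyl)oxy]phenyl}pentadec-7-enal A4, then desilylation to 19. The stereocentre would be set last, by catalyst control.
- Why turned down: A4 must already carry the arene, the whole chain and the Z-alkene, so the route to it is fully linear and the key step adds only two carbons. Unbranched aliphatic aldehydes are the weakest substrate class for this reaction. An enantiomeric excess fixed in the penultimate step of an oily series cannot be upgraded.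

**Alternative 3:** cut at C5(aryl)–C1', following the biogenetic logic (fatty-acyl starter → alkylresorcinol).
- Forward key step: nickel- or iron-catalysed decarboxylative arylation of the redox-active ester of (9Z,16S)-16-[(tert-butyldimethylsilyl)oxy]octadec-9-enoic acid A5 with the aryl-metal reagent derived from 2 (cf. 4), to give 18.
- Why turned down: A5 contains 18 of the 23 carbons and both stereo-elements, so the precursor is hardly simpler than the product. The bond made is the easiest one of the molecule (step 2 forms it on a trivial substrate). A5 itself would still need an olefination and a carbinol synthesis, i.e. Alternative 1 plus two steps.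

Key step: step 7

## Route

**Step 1**  
Reactants: 1 5-bromobenzene-1,3-diol  
Product: 2 1-bromo-3,5-bis[(tert-butyldimethylsilyl)oxy]benzene  
Conditions: TBSCl (2.3 equiv), imidazole (5 equiv), DMF, 0 °C → rt  
Reagents that add atoms: tert-butyldimethylsilyl chloride, `CC(C)(C)[Si](C)(C)Cl`  
Why: Standard imidazole-mediated silylation of phenols; the TBS ethers mask the acidic OH groups for Grignard formation, should survive hydride, ylide and reductive electrolysis, and fall together with the carbinol silyl ether in one final fluoride step.

**Step 2**  
Reactants: 2 1-bromo-3,5-bis[(tert-butyldimethylsilyl)oxy]benzene, 3 ethyl 8-bromooctanoate  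
Product: 5 ethyl 8-{3,5-bis[(tert-butyldimethylsilyl)oxy]phenyl}octanoate, via aryl Grignard reagent 4 (not isolated)  
Conditions: Mg (1.3 equiv), cat. I2, THF, 45 °C; then slow addition of 4/TMEDA (1.2 equiv) to 3 and FeCl3 (5 mol %), THF, 0 °C  
Reagents that add atoms: none  
Why: Iron-catalysed Kumada-type cross-coupling of an aryl Grignard reagent with a primary alkyl bromide forms the C5(aryl)–C1' bond; slow addition at 0 °C keeps the Grignard concentration low, so coupling should outrun addition to the ester.

**Step 3**  
Reactants: 5 ethyl 8-{3,5-bis[(tert-butyldimethylsilyl)oxy]phenyl}octanoate  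
Product: 6 8-{3,5-bis[(tert-butyldimethylsilyl)oxy]phenyl}octanal  
Conditions: DIBAL-H (1.1 equiv), CH2Cl2, −78 °C; MeOH, then aq. Rochelle salt  
Reagents that add atoms: none  
Why: Partial ester reduction with DIBAL-H; the tetrahedral aluminium hemiacetal persists at −78 °C until work-up, which should prevent over-reduction, and the silyl ethers are inert.

**Step 4**  
Reactants: 6 8-{3,5-bis[(tert-butyldimethylsilyl)oxy]phenyl}octanal, 7 (4-carboxybutyl)triphenylphosphonium bromide  
Product: 9 (5Z)-13-{3,5-bis[(tert-butyldimethylsilyl)oxy]phenyl}tridec-5-enoic acid, via phosphonium ylide 8 (not isolated)  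
Conditions: 7 (1.5 equiv), NaHMDS (3.0 equiv), THF, 0 °C → rt; then 6, −78 °C → rt; aq. HCl to pH 4  
Reagents that add atoms: none  
Why: Wittig olefination with a non-stabilised, lithium-free ylide under kinetic control should proceed through the cis-oxaphosphetane and give the Z-alkene C8'=C9'; the carboxylate travels as its sodium salt, and mild acidification spares the aryl silyl ethers.

**Step 5**  
Reactants: 10 ethyl 4-oxohexanoate  
Product: 12 (5S)-5-ethyloxolan-2-one, via hydroxy ester 11 (not isolated)  
Conditions: H2 (100 atm), Ru(II)–(S)-BINAP dichloride catalyst (0.2 mol %), EtOH, 35 °C; then TsOH (cat.), toluene, 60 °C  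
Reagents that add atoms: none  
Why: Noyori-type asymmetric hydrogenation of a 4-oxo ester; chelation of the ester carbonyl to ruthenium distinguishes the ester arm from the ethyl group, so hydrogen should be delivered to one face and set C15' as S, and acid-catalysed lactonisation then traps the alcohol without touching the C–O stereocentre.

**Step 6**  
Reactants: 12 (5S)-5-ethyloxolan-2-one  
Product: 15 (4S)-4-[(tert-butyldimethylsilyl)oxy]hexanoic acid, via potassium hydroxy carboxylate 13 (not isolated), via bis-silyl derivative 14 (not isolated)  
Conditions: KOH (1.05 equiv), MeOH/H2O, rt, evaporate; TBSCl (2.5 equiv), imidazole (5 equiv), DMF, rt; K2CO3 (1.5 equiv), MeOH/THF/H2O, rt; aq. HCl to pH 4–5, 0 °C  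
Reagents that add atoms: potassium hydroxide, `[K+].[OH-]`; tert-butyldimethylsilyl chloride, `CC(C)(C)[Si](C)(C)Cl`  
Why: Saponification opens the lactone by acyl–oxygen cleavage (stereocentre untouched), exhaustive silylation gives silyl ether and silyl ester, and mild carbonate hydrolysis should cleave only the labile silyl ester; the γ-silyloxy acid cannot relactonise.

**Step 7**  
Reactants: 9 (5Z)-13-{3,5-bis[(tert-butyldimethylsilyl)oxy]phenyl}tridec-5-enoic acid, 15 (4S)-4-[(tert-butyldimethylsilyl)oxy]hexanoic acid  
Product: 18 1,3-bis[(tert-butyldimethylsilyl)oxy]-5-[(8Z,15S)-15-[(tert-butyldimethylsilyl)oxy]heptadec-8-en-1-yl]benzene, via alkenyl NHPI ester 16 (not isolated), via silyloxy NHPI ester 17 (not isolated)  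
Conditions: 9 (1 equiv), 15 (3 equiv), N-hydroxyphthalimide (4.1 equiv), DIC (4.1 equiv), NMP, rt; then NiCl2·6H2O (20 mol %), 2,2':6',2''-terpyridine (20 mol %), AgNO3 (0.3 equiv), Mg(+)/RVC(−), undivided cell, constant current, rt; aq. NH4Cl/dil. HCl work-up  
Reagents that add atoms: none  
Why: The carbodiimide converts both acids into the N-acyloxyphthalimides 16 and 17 in the flask; cathodically generated low-valent nickel (assisted by the silver-coated cathode) transfers one electron to each ester, which loses phthalimide anion and CO2 to give a primary alkyl radical, and sequential radical capture at nickel followed by reductive elimination from a dialkylnickel(III) species forms the C12'–C13' bond, while the magnesium anode supplies the electrons. The closest known reaction type is the Ni-electrocatalytic doubly decarboxylative C(sp3)–C(sp3) cross-coupling of in situ formed redox-active esters, known for primary–primary pairs that carry protected carbinols and isolated alkenes. No ring is closed and no stereocentre is formed: C15' was fixed in step 5, lies γ to the radical carbon C13' and takes part in no bond change. The Z geometry of C8'=C9' should survive because the radical from 16 sits on C12', three methylenes from C9', where neither allylic delocalisation nor a 5-exo cyclisation is possible (only disfavoured 4-exo or 5-endo modes). The selectivity that the step needs is hetero- over homo-coupling of two primary radicals of like reactivity; it is secured statistically by the threefold excess of the short acid 15, so that 16 should be consumed mainly in the crossed product, and the small non-polar homodimer of 17 is removed by chromatography. The γ-position of the silyloxy group excludes β-alkoxy elimination from the alkylnickel intermediate, and the reductive regime leaves the electron-rich arene and its silyl ethers untouched, which an anodic Kolbe coupling would not guarantee.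

**Step 8**  
Reactants: 18 1,3-bis[(tert-butyldimethylsilyl)oxy]-5-[(8Z,15S)-15-[(tert-butyldimethylsilyl)oxy]heptadec-8-en-1-yl]benzene  
Product: 19 5-[(8Z,15S)-15-hydroxyheptadec-8-en-1-yl]benzene-1,3-diol (Hansfordiol G)  
Conditions: TBAF (4 equiv), THF, 0 °C → rt; aq. NH4Cl  
Reagents that add atoms: none  
Why: Fluoride-driven cleavage of all three Si–O bonds (formation of the strong Si–F bond); the aryl silyl ethers should go quickly and the secondary one at room temperature, under conditions that affect neither the Z-alkene nor the stereocentre.

## Compound list

```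
1 | 5-bromobenzene-1,3-diol | Oc1cc(O)cc(Br)c1 | starting material
2 | 1-bromo-3,5-bis[(tert-butyldimethylsilyl)oxy]benzene | CC(C)(C)[Si](C)(C)Oc1cc(Br)cc(O[Si](C)(C)C(C)(C)C)c1 | intermediate
3 | ethyl 8-bromooctanoate | CCOC(=O)CCCCCCCBr | starting material
4 | {3,5-bis[(tert-butyldimethylsilyl)oxy]phenyl}magnesium bromide | CC(C)(C)[Si](C)(C)Oc1cc([Mg]Br)cc(O[Si](C)(C)C(C)(C)C)c1 | intermediate
5 | ethyl 8-{3,5-bis[(tert-butyldimethylsilyl)oxy]phenyl}octanoate | CCOC(=O)CCCCCCCc1cc(O[Si](C)(C)C(C)(C)C)cc(O[Si](C)(C)C(C)(C)C)c1 | intermediate
6 | 8-{3,5-bis[(tert-butyldimethylsilyl)oxy]phenyl}octanal | O=CCCCCCCCc1cc(O[Si](C)(C)C(C)(C)C)cc(O[Si](C)(C)C(C)(C)C)c1 | intermediate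
7 | (4-carboxybutyl)triphenylphosphonium bromide | OC(=O)CCCC[P+](c1ccccc1)(c1ccccc1)c1ccccc1.[Br-] | starting material
8 | sodium 5-(triphenyl-lambda5-phosphanylidene)pentanoate | [Na+].[O-]C(=O)CCCC=P(c1ccccc1)(c1ccccc1)c1ccccc1 | intermediate
9 | (5Z)-13-{3,5-bis[(tert-butyldimethylsilyl)oxy]phenyl}tridec-5-enoic acid | OC(=O)CCC/C=C\CCCCCCCc1cc(O[Si](C)(C)C(C)(C)C)cc(O[Si](C)(C)C(C)(C)C)c1 | intermediate
10 | ethyl 4-oxohexanoate | CCOC(=O)CCC(=O)CC | starting material
11 | ethyl (4S)-4-hydroxyhexanoate | CC[C@H](O)CCC(=O)OCC | intermediate
12 | (5S)-5-ethyloxolan-2-one | CC[C@H]1CCC(=O)O1 | intermediate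
13 | potassium (4S)-4-hydroxyhexanoate | CC[C@H](O)CCC(=O)[O-].[K+] | intermediate
14 | tert-butyldimethylsilyl (4S)-4-[(tert-butyldimethylsilyl)oxy]hexanoate | CC[C@H](O[Si](C)(C)C(C)(C)C)CCC(=O)O[Si](C)(C)C(C)(C)C | intermediate
15 | (4S)-4-[(tert-butyldimethylsilyl)oxy]hexanoic acid | CC[C@H](O[Si](C)(C)C(C)(C)C)CCC(=O)O | intermediate
16 | 1,3-dioxoisoindolin-2-yl (5Z)-13-{3,5-bis[(tert-butyldimethylsilyl)oxy]phenyl}tridec-5-enoate | O=C(CCC/C=C\CCCCCCCc1cc(O[Si](C)(C)C(C)(C)C)cc(O[Si](C)(C)C(C)(C)C)c1)ON1C(=O)c2ccccc2C1=O | intermediate
17 | 1,3-dioxoisoindolin-2-yl (4S)-4-[(tert-butyldimethylsilyl)oxy]hexanoate | CC[C@H](O[Si](C)(C)C(C)(C)C)CCC(=O)ON1C(=O)c2ccccc2C1=O | intermediate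
18 | 1,3-bis[(tert-butyldimethylsilyl)oxy]-5-[(8Z,15S)-15-[(tert-butyldimethylsilyl)oxy]heptadec-8-en-1-yl]benzene | CC[C@H](O[Si](C)(C)C(C)(C)C)CCCCC/C=C\CCCCCCCc1cc(O[Si](C)(C)C(C)(C)C)cc(O[Si](C)(C)C(C)(C)C)c1 | intermediate
19 | 5-[(8Z,15S)-15-hydroxyheptadec-8-en-1-yl]benzene-1,3-diol (Hansfordiol G) | CC[C@H](O)CCCCC/C=C\CCCCCCCc1cc(O)cc(O)c1 | target
```

## Step count and least certain steps

Total step count: 8. Longest linear sequence: 6 (steps 1, 2, 3, 4, 7, 8); the chiral branch (steps 5, 6) joins at step 7.

**Step 7 (key step).**
- What may go wrong: statistical homo-coupling, together with premature reduction or β-hydride elimination of the alkylnickel intermediates, would drain acid 9 into decarboxylated alkane and alkene. Aryl silyl groups could be lost slowly in NMP in the presence of Mg2+ and phthalimide anion. The Z-alkene could isomerise if a nickel hydride builds up.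
- Fallback (polar, chiral-pool): it sets out from 9 and comes back to the route at 19. Reduction of 9 with LiAlH4 (THF, 0 °C) would give (5Z)-13-{3,5-bis[(tert-butyldimethylsilyl)oxy]phenyl}tridec-5-en-1-ol F1. Appel bromination (CBr4, PPh3) would give 1-[(8Z)-13-bromotridec-8-en-1-yl]-3,5-bis[(tert-butyldimethylsilyl)oxy]benzene F2. Magnesium insertion at low temperature (to limit 5-exo closure of the transient radical) would give {(5Z)-13-{3,5-bis[(tert-butyldimethylsilyl)oxy]phenyl}tridec-5-en-1-yl}magnesium bromide F3. With CuI catalysis F3 should open commercial (S)-1,2-epoxybutane (`CC[C@H]1CO1`) at its CH2 group to (3S,9Z)-17-{3,5-bis[(tert-butyldimethylsilyl)oxy]phenyl}heptadec-9-en-3-ol F4; the stereocentre is bought and not touched. Desilylation of F4 under the conditions of step 8 gives 19.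

**Step 4 (Wittig olefination).**
- What may go wrong: stereochemical drift through reversible oxaphosphetane formation would give more E-isomer than can be removed from 9 (argentation chromatography of the acid is the intended purification). Excess base could partly cleave the aryl silyl ethers.
- Fallback (alkyne and semi-hydrogenation): it sets out from 2 (through 4) and comes back at 9. Copper-catalysed coupling of 4 with an excess of 1,7-dibromoheptane would give 1-(7-bromoheptyl)-3,5-bis[(tert-butyldimethylsilyl)oxy]benzene F5. Alkylation of the dianion of hex-5-ynoic acid (n-BuLi, THF/DMPU) with F5 would give 13-{3,5-bis[(tert-butyldimethylsilyl)oxy]phenyl}tridec-5-ynoic acid F6. Lindlar semi-hydrogenation (syn-addition of hydrogen on the poisoned surface) should deliver 9.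

**Step 2 (iron-catalysed aryl–alkyl coupling).**
- What may go wrong: addition of the aryl Grignard reagent to the ester, biaryl homo-coupling, and β-hydride elimination from the alkyl-iron intermediate.
- Fallback (B-alkyl Suzuki–Miyaura coupling): it sets out from 2 and comes back at 5. Hydroboration of commercial ethyl oct-7-enoate with 9-BBN would give ethyl 8-(9-borabicyclo[3.3.1]nonan-9-yl)octanoate F7, which is coupled with 2 under Pd(dppf)Cl2/K3PO4 (THF, little water, 60 °C).

**Step 5 (asymmetric hydrogenation).**
- What may go wrong: insufficient enantioselectivity, or the opposite facial sense to the one assumed (the seven-membered chelate differs from that of β-keto esters), and incomplete lactonisation. The sign of rotation of 12 must be checked before step 6.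
- Fallback (chiral pool): it does not set out from a numbered compound but from commercial (S)-1,2-epoxybutane in place of 10, and comes back at 15. CuI-catalysed opening with allylmagnesium bromide would give (3S)-hept-6-en-3-ol F8. Silylation (TBSCl, imidazole) would give tert-butyl{[(3S)-hept-6-en-3-yl]oxy}dimethylsilane F9. Oxidative cleavage of the terminal alkene (RuCl3 cat., NaIO4) gives 15. This also bypasses step 6.

## Further compounds

```
F1 | step 7 | (5Z)-13-{3,5-bis[(tert-butyldimethylsilyl)oxy]phenyl}tridec-5-en-1-ol | OCCCC/C=C\CCCCCCCc1cc(O[Si](C)(C)C(C)(C)C)cc(O[Si](C)(C)C(C)(C)C)c1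
F2 | step 7 | 1-[(8Z)-13-bromotridec-8-en-1-yl]-3,5-bis[(tert-butyldimethylsilyl)oxy]benzene | BrCCCC/C=C\CCCCCCCc1cc(O[Si](C)(C)C(C)(C)C)cc(O[Si](C)(C)C(C)(C)C)c1
F3 | step 7 | {(5Z)-13-{3,5-bis[(tert-butyldimethylsilyl)oxy]phenyl}tridec-5-en-1-yl}magnesium bromide | Br[Mg]CCCC/C=C\CCCCCCCc1cc(O[Si](C)(C)C(C)(C)C)cc(O[Si](C)(C)C(C)(C)C)c1
F4 | step 7 | (3S,9Z)-17-{3,5-bis[(tert-butyldimethylsilyl)oxy]phenyl}heptadec-9-en-3-ol | CC[C@H](O)CCCCC/C=C\CCCCCCCc1cc(O[Si](C)(C)C(C)(C)C)cc(O[Si](C)(C)C(C)(C)C)c1
F5 | step 4 | 1-(7-bromoheptyl)-3,5-bis[(tert-butyldimethylsilyl)oxy]benzene | BrCCCCCCCc1cc(O[Si](C)(C)C(C)(C)C)cc(O[Si](C)(C)C(C)(C)C)c1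
F6 | step 4 | 13-{3,5-bis[(tert-butyldimethylsilyl)oxy]phenyl}tridec-5-ynoic acid | OC(=O)CCCC#CCCCCCCCc1cc(O[Si](C)(C)C(C)(C)C)cc(O[Si](C)(C)C(C)(C)C)c1
F7 | step 2 | ethyl 8-(9-borabicyclo[3.3.1]nonan-9-yl)octanoate | CCOC(=O)CCCCCCCB1C2CCCC1CCC2
F8 | step 5 | (3S)-hept-6-en-3-ol | CC[C@H](O)CCC=C
F9 | step 5 | tert-butyl{[(3S)-hept-6-en-3-yl]oxy}dimethylsilane | CC[C@H](O[Si](C)(C)C(C)(C)C)CCC=C
A1 | alternative 1 | [(7S)-7-[(tert-butyldimethylsilyl)oxy]nonyl]triphenylphosphonium bromide | CC[C@H](O[Si](C)(C)C(C)(C)C)CCCCCC[P+](c1ccccc1)(c1ccccc1)c1ccccc1.[Br-]
A2 | alternative 1 | (3S)-dec-9-en-3-ol | CC[C@H](O)CCCCCC=C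
A3 | alternative 1 | 5-(non-8-en-1-yl)benzene-1,3-diol | C=CCCCCCCCc1cc(O)cc(O)c1
A4 | alternative 2 | (7Z)-15-{3,5-bis[(tert-butyldimethylsilyl)oxy]phenyl}pentadec-7-enal | O=CCCCCC/C=C\CCCCCCCc1cc(O[Si](C)(C)C(C)(C)C)cc(O[Si](C)(C)C(C)(C)C)c1
A5 | alternative 3 | (9Z,16S)-16-[(tert-butyldimethylsilyl)oxy]octadec-9-enoic acid | CC[C@H](O[Si](C)(C)C(C)(C)C)CCCCC/C=C\CCCCCCCC(=O)O
```
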